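Read the solid substrate column of these runs as a rate in M per minute; you can then reckon the flask from that rate and the decay of target.

| flask | solid substrate | target | remark | time |
|---|---|---|---|---|
| south | 0.50 M | 10 mM | run made earlier |  |
| east | 2 M | 10 mM | run made earlier |  |
| north | 1 M | 20 mM | run made earlier |  |
| flask | 1.0 M | 10.0 mM |  | 2.0 h |

| run | time / min | target / % | solid substrate / % |
|---|---|---|---|
| south | 1.00 | 41.8 | 54.9 |
| south | 4.00 | 93.1 | 0.2 |
| south | 20.0 | 55.7 | 0.1 |
| south | 80.0 | 7.7 | 0 |
| east | 1.00 | 10.4 | 90.0 |
| east | 4.00 | 44.3 | 54.2 |
| east | 20.0 | 61.2 | 0.6 |
| east | 80.0 | 8.0 | 0.4 |
| north | 1.00 | 23.2 | 76.7 |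
| north | 4.00 | 90.0 | 6.0 |
| north | 20.0 | 58.1 | 0 |
| north | 80.0 | 8.5 | 0.1 |

(standard deviation of a reading: 0.5 percentage points)

- as a solid, counted per litre of solution: solid substrate
- at the start none of the solid substrate is in solution

- the moment within 2.0 h at which there is most target
- the amount of target, in percent of the solid substrate charged, at that time

Between 1.00 min and 4.00 min the east run, charged with 2 M, loses solid substrate at 0.239 M/min. Over the same interval the north run, charged with 1 M, loses 0.236 M/min, so this looks like a zero-order feed with dissolution as the rate-limiting step.

Next, read across a row: at 4.00 min the east run holds 98.5% as target plus solid substrate, so in the east run nearly all of what has left the solid stands as target. Then read down the target column: from 20.0 min to 80.0 min the south run, taken as first order, reads k = 0.0330 /min for the loss of target.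

Now compare the two rates. My carried quantity is the loss number, k·c(solid substrate) over the feed, the loss of a whole charge standing as target against the feed rate: 0.138 for this flask. The loss starts small and grows with c(target), yet even at a whole charge standing as target it stays below the feed, so I expect target to rise until the solid is reckoned gone, at 0.0698 h. A steady feed keeps 93.4% of the charge by then, and with the surviving seed I reckon 94.3%.

The forecast gives 0.072 h (0.066 h to 0.08 h) and 94% (92% to 96%), holding that “it peaks when the solid runs out”. Its time is slightly later than mine, and its amount matches mine.

The flask gives 94.5% at 0.0715 h, inside both ranges of the forecast.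

    starting material → target (k = 1.30 × 10⁻⁵ /min)
    starting material + target → 2 target (k = 64.0 /M/min)
    solid substrate ⇌ starting material, rate k3*(cs3 - [starting material]) while solid is left; crystals form when [starting material] > cs3 (solubility = 0.620 M, k = 0.390 /min)
    target → over-reaction product (k = 0.0320 /min)

At 0.0715 h the flask holds 6.44% of over-reaction product, and the loss number puts the share lost from the feed at 6.60%. For the neighbour flask charged with 0.25 M of solid substrate, the loss number is 0.0345, which with its seed reckons to 102% of the solid substrate charged. The computed best of that neighbour is 102%.

Readings and results are simulated on assumed constants, noise included.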